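**Retrosynthetic overview**
1. Target 14 comes from 13 by removing two O-benzyl groups; 13 is cut at the depside ester C–O bond into acid 11 and the 4-OH of methyl orsellinate 6.
2. 6 comes from aromatisation (Br2, then H2/Pd) of cyclic dione 4; 4 comes from an intermolecular Michael addition of methyl acetoacetate 1 to methyl crotonate 2 (key C–C bond), followed by Dieckmann closure.
3. 11 comes from commercial methyl 3-methylorsellinate (atraric acid) 8 by C5 chlorination, bis-benzylation and saponification.
4. Ring order: the orsellinate ring is the only ring built (carbocycle in step 1, arene in steps 2–3); the chlorinated ring is bought as an arene; the two arenes are joined last.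

Assumption: the target has no stereocentre, so no stereocontrol is needed; the sp3 centres of 3, 4 and 5 are carried as mixtures and vanish on aromatisation.
Convention: where one reagent does the same operation twice in one step (steps 2, 3, 5, 8) the singly reacted species is not numbered, and salt or boron-ester forms that are only protonated or hydrolysed at work-up are not numbered.

**Step 1**
Reactants: 1 methyl acetoacetate; 2 methyl (E)-but-2-enoate (methyl crotonate)
Product: 4 methyl 6-methyl-2,4-dioxocyclohexane-1-carboxylate (methyl dihydroorsellinate; racemic; keto–enol mixture), via Michael adduct 3 (not isolated)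
Conditions: NaOMe (1.1 eq), MeOH, reflux, 4 h; then aq. HCl, 0 °C
Reagents that add atoms: none
Why: The sodium enolate of the β-keto ester adds 1,4 to the crotonate (intermolecular Michael addition) and the acetyl CH3 of adduct 3 then closes onto the distal ester (Dieckmann/Claisen condensation), driven by formation of the stabilised enolate of the cyclic β-diketone; the two sp3 centres are irrelevant because step 2 destroys them.

**Step 2**
Reactants: 4 methyl 6-methyl-2,4-dioxocyclohexane-1-carboxylate
Product: 7 methyl 3,5-dibromo-2,4-dihydroxy-6-methylbenzoate, via 3-bromo-dione 5 (not isolated), via methyl orsellinate 6 (not isolated)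
Conditions: Br2 (3.05 eq), AcOH, rt; pour into H2O
Reagents that add atoms: bromine, BrBr
Why: α-Bromination of the enolised dione followed by loss of HBr and tautomerisation aromatises the ring (bromination–dehydrobromination), and the electron-rich resorcinol 6 is at once brominated at both free positions (SEAr), so driving to the single crystalline dibromide avoids mixtures.

**Step 3**
Reactants: 7 methyl 3,5-dibromo-2,4-dihydroxy-6-methylbenzoate
Product: 6 methyl orsellinate (methyl 2,4-dihydroxy-6-methylbenzoate)
Conditions: H2 (1 atm), 10% Pd/C, NaOAc (2.5 eq), MeOH, rt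
Reagents that add atoms: none
Why: Pd-catalysed hydrogenolysis of both aryl C–Br bonds (hydrodehalogenation) with NaOAc as HBr scavenger leaves the ester, the phenols and the arene untouched.

**Step 4**
Reactants: 8 methyl 2,4-dihydroxy-3,6-dimethylbenzoate (atraric acid)
Product: 9 methyl 5-chloro-2,4-dihydroxy-3,6-dimethylbenzoate
Conditions: SO2Cl2 (1.05 eq), Et2O, 0 °C → rt
Reagents that add atoms: sulfuryl chloride, O=S(=O)(Cl)Cl
Why: Electrophilic aromatic chlorination (SEAr) can only take place at C5, the sole unsubstituted ring carbon, which is ortho to the 4-OH and para to the 2-OH, and one equivalent at 0 °C prevents ipso attack.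

**Step 5**
Reactants: 9 methyl 5-chloro-2,4-dihydroxy-3,6-dimethylbenzoate
Product: 10 methyl 2,4-bis(benzyloxy)-5-chloro-3,6-dimethylbenzoate
Conditions: BnBr (2.5 eq), K2CO3 (4 eq), DMF, 70 °C
Reagents that add atoms: benzyl bromide, BrCc1ccccc1
Why: Williamson ether synthesis in DMF with heating alkylates both the flanked 4-OH and the hydrogen-bonded 2-OH, and the methyl ester and aryl chloride are inert to carbonate.

**Step 6**
Reactants: 10 methyl 2,4-bis(benzyloxy)-5-chloro-3,6-dimethylbenzoate
Product: 11 2,4-bis(benzyloxy)-5-chloro-3,6-dimethylbenzoic acid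
Conditions: KOH (10 eq), DMSO–H2O (4:1), 90 °C; then 1 M HCl, 0 °C
Reagents that add atoms: potassium hydroxide, [K+].[OH-]
Why: Saponification of the di-ortho-substituted methyl ester needs the poorly solvated hydroxide of aqueous DMSO, to which the benzyl ethers and the unactivated aryl chloride are stable.

**Step 7**
Reactants: 11 2,4-bis(benzyloxy)-5-chloro-3,6-dimethylbenzoic acid; 6 methyl orsellinate
Product: 13 methyl 4-{[2,4-bis(benzyloxy)-5-chloro-3,6-dimethylbenzoyl]oxy}-2-hydroxy-6-methylbenzoate, via mixed trifluoroacetic anhydride 12 (not isolated)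
Conditions: (CF3CO)2O (3 eq), toluene, 0 °C → rt
Reagents that add atoms: none
Why: TFAA turns the hindered acid into mixed anhydride 12 (an acylium equivalent) that acylates the free 4-OH of 6, while the 2-OH stays locked in a hydrogen bond to the ester carbonyl (mixed-anhydride esterification, the standard depside coupling).

**Step 8**
Reactants: 13 methyl 4-{[2,4-bis(benzyloxy)-5-chloro-3,6-dimethylbenzoyl]oxy}-2-hydroxy-6-methylbenzoate
Product: 14 methyl 4-[(5-chloro-2,4-dihydroxy-3,6-dimethylbenzoyl)oxy]-2-hydroxy-6-methylbenzoate (target, CNP0171762.0)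
Conditions: BCl3 (5 eq, 1 M in CH2Cl2), C6HMe5 (6 eq), CH2Cl2, −78 → −40 °C; then H2O
Reagents that add atoms: none
Why: Lewis-acid debenzylation in which BCl3 activates the aryl benzyl ethers and pentamethylbenzene traps the benzyl cations (Friedel–Crafts scavenging) leaves the aryl chloride, the methyl ester and the depside ester intact, which hydrogenolysis might not.

**Compound list**
1 | methyl acetoacetate | CC(=O)CC(=O)OC | starting material
2 | methyl (E)-but-2-enoate (methyl crotonate) | C/C=C/C(=O)OC | starting material
3 | dimethyl 2-acetyl-3-methylpentanedioate (Michael adduct, diastereomer mixture, racemic) | COC(=O)CC(C)C(C(C)=O)C(=O)OC | intermediate (not isolated)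
4 | methyl 6-methyl-2,4-dioxocyclohexane-1-carboxylate (methyl dihydroorsellinate, racemic, keto–enol mixture) | COC(=O)C1C(C)CC(=O)CC1=O | intermediate
5 | methyl 3-bromo-6-methyl-2,4-dioxocyclohexane-1-carboxylate (stereoisomer mixture) | COC(=O)C1C(C)CC(=O)C(Br)C1=O | intermediate (not isolated)
6 | methyl orsellinate (methyl 2,4-dihydroxy-6-methylbenzoate) | COC(=O)c1c(C)cc(O)cc1O | intermediate (transient in step 2, isolated in step 3)
7 | methyl 3,5-dibromo-2,4-dihydroxy-6-methylbenzoate | COC(=O)c1c(C)c(Br)c(O)c(Br)c1O | intermediate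
8 | methyl 2,4-dihydroxy-3,6-dimethylbenzoate (atraric acid) | COC(=O)c1c(C)cc(O)c(C)c1O | starting material
9 | methyl 5-chloro-2,4-dihydroxy-3,6-dimethylbenzoate | COC(=O)c1c(C)c(Cl)c(O)c(C)c1O | intermediate
10 | methyl 2,4-bis(benzyloxy)-5-chloro-3,6-dimethylbenzoate | COC(=O)c1c(C)c(Cl)c(OCc2ccccc2)c(C)c1OCc1ccccc1 | intermediate
11 | 2,4-bis(benzyloxy)-5-chloro-3,6-dimethylbenzoic acid | OC(=O)c1c(C)c(Cl)c(OCc2ccccc2)c(C)c1OCc1ccccc1 | intermediate
12 | 2,4-bis(benzyloxy)-5-chloro-3,6-dimethylbenzoic trifluoroacetic anhydride | FC(F)(F)C(=O)OC(=O)c1c(C)c(Cl)c(OCc2ccccc2)c(C)c1OCc1ccccc1 | intermediate (not isolated)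
13 | methyl 4-{[2,4-bis(benzyloxy)-5-chloro-3,6-dimethylbenzoyl]oxy}-2-hydroxy-6-methylbenzoate | COC(=O)c1c(C)cc(OC(=O)c2c(C)c(Cl)c(OCc3ccccc3)c(C)c2OCc2ccccc2)cc1O | intermediate
14 | methyl 4-[(5-chloro-2,4-dihydroxy-3,6-dimethylbenzoyl)oxy]-2-hydroxy-6-methylbenzoate | COC(=O)c1c(C)cc(OC(=O)c2c(C)c(Cl)c(O)c(C)c2O)cc1O | target

**Totals**
Total step count: 8. Longest linear sequence: 5 steps (1 → 2 → 3 → 7 → 8 from 1 and 2; equally 4 → 5 → 6 → 7 → 8 from 8).

**Three steps most likely to fail**

Step 2 (bromination–aromatisation) may give mixtures of partly brominated or non-aromatised material. The fallback builds the arene at the right oxidation level and needs no oxidation. It sets out from 1 and comes back to the route at 6. Compound 1 is deprotonated twice (NaH, then n-BuLi, THF, 0 °C) and the dianion attacks the ester of a second molecule of 1 on warming to reflux (intermolecular Claisen condensation). This gives methyl 3,5,7-trioxooctanoate F1, which is not isolated and cyclises by intramolecular aldol condensation and dehydration on mildly basic work-up to 6, bypassing 4, 5 and 7.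

Step 7 (depside coupling) joins a di-ortho-substituted acid to a phenol; acid-mediated C-acylation of the orsellinate ring or loss of the ortho benzyl group could compete. The fallback switches from acylium chemistry to base-mediated O-acylation with an isolated acyl chloride. It sets out from 11 and comes back at 13. Acid 11 is converted under neutral conditions (1-chloro-N,N,2-trimethylprop-1-en-1-amine, CH2Cl2, rt) into 2,4-bis(benzyloxy)-5-chloro-3,6-dimethylbenzoyl chloride F2. F2 is then added to the 4-O-potassium salt of 6 (K2CO3, acetone, reflux), where only the more acidic, non-chelated 4-OH is deprotonated, to give 13.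

Step 8 (global debenzylation) may cleave the depside ester or stall at the hindered 4-O-benzyl ether. The fallback moves chlorination to the end so that plain hydrogenolysis can be used with no C–Cl bond present. It sets out from 8 and comes back at 14. Compound 8 is bis-benzylated (BnBr, K2CO3, DMF, 70 °C) to methyl 2,4-bis(benzyloxy)-3,6-dimethylbenzoate F3 and saponified (KOH, DMSO–H2O, 90 °C) to 2,4-bis(benzyloxy)-3,6-dimethylbenzoic acid F4. F4 is activated with TFAA in toluene as 2,4-bis(benzyloxy)-3,6-dimethylbenzoic trifluoroacetic anhydride F5, which acylates 6 to methyl 4-{[2,4-bis(benzyloxy)-3,6-dimethylbenzoyl]oxy}-2-hydroxy-6-methylbenzoate F6. Hydrogenolysis (H2, Pd/C, EtOAc, rt) gives methyl 4-[(2,4-dihydroxy-3,6-dimethylbenzoyl)oxy]-2-hydroxy-6-methylbenzoate F7. F7 is chlorinated last (SO2Cl2 1.0 eq, Et2O, 0 °C) at the single free position of the much more electron-rich dihydroxy ring to give 14.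

**Further compounds**
F1 | step 2 | methyl 3,5,7-trioxooctanoate | COC(=O)CC(=O)CC(=O)CC(C)=O
F2 | step 7 | 2,4-bis(benzyloxy)-5-chloro-3,6-dimethylbenzoyl chloride | ClC(=O)c1c(C)c(Cl)c(OCc2ccccc2)c(C)c1OCc1ccccc1
F3 | step 8 | methyl 2,4-bis(benzyloxy)-3,6-dimethylbenzoate | COC(=O)c1c(C)cc(OCc2ccccc2)c(C)c1OCc1ccccc1
F4 | step 8 | 2,4-bis(benzyloxy)-3,6-dimethylbenzoic acid | OC(=O)c1c(C)cc(OCc2ccccc2)c(C)c1OCc1ccccc1
F5 | step 8 | 2,4-bis(benzyloxy)-3,6-dimethylbenzoic trifluoroacetic anhydride | FC(F)(F)C(=O)OC(=O)c1c(C)cc(OCc2ccccc2)c(C)c1OCc1ccccc1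
F6 | step 8 | methyl 4-{[2,4-bis(benzyloxy)-3,6-dimethylbenzoyl]oxy}-2-hydroxy-6-methylbenzoate | COC(=O)c1c(C)cc(OC(=O)c2c(C)cc(OCc3ccccc3)c(C)c2OCc2ccccc2)cc1O
F7 | step 8 | methyl 4-[(2,4-dihydroxy-3,6-dimethylbenzoyl)oxy]-2-hydroxy-6-methylbenzoate | COC(=O)c1c(C)cc(OC(=O)c2c(C)cc(O)c(C)c2O)cc1O
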